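**Retrosynthetic overview**

1. Target 14 ⇐ O-benzyl flavone 13 (benzyl removal) ⇐ chromone 11 + veratrole 12, joined by a twofold C–H (cross-dehydrogenative) coupling that makes the bond from pyranone C2 to aryl C1′.
2. Enabling feature: in 11 the pyranone ring is a vinylogous ester O1–C2=C3–C4=O whose C2–H is the β-C–H, and the benzo ring carries oxygen on C5, C6, C7 and C8, so C2–H and C3–H are the only C–H bonds of the bicycle; in veratrole C4–H and C5–H are equivalent and unhindered.
3. 11 ⇐ o-hydroxyacetophenone 9 (enaminone annulation) ⇐ diol 8 ⇐ phenol 4 ⇐ 1,2,4,5-tetramethoxybenzene 1; the twofold symmetry of 4 and of its acylation product fixes the site of acylation and of the ortho demethylation, and leaves the C7 oxygen as the only one that is not a methyl ether.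
4. Ring order: the benzo ring (from 1) and the dimethoxyphenyl ring (12) are bought; the pyranone ring is closed in step 4; the aryl ring is attached in step 5.

Key step: step 5

Remark: the target is a planar, achiral flavone with no stereocentre or other stereogenic element, so no stereocontrol is required; the only stereo descriptor in the route is the E geometry of enaminone 10. Compounds 1 and 12 are taken as commercially available.

**Route**

Step 1
Reactants: 1 1,2,4,5-tetramethoxybenzene
Product: 4 2,3,5,6-tetramethoxyphenol, via aryllithium 2 (not isolated), via dimethyl arylboronate 3 (not isolated)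
Conditions: n-BuLi (1.2 equiv), TMEDA, THF, 0 °C→rt; B(OMe)3, −78 °C→rt; AcOH, 30% aq. H2O2, 0 °C→rt
Reagents that add atoms: hydrogen peroxide, OO
Why: Directed ortho-lithiation at a C–H flanked by two methoxy groups (both ring C–H are equivalent), borylation and oxidative 1,2-aryl migration from boron to oxygen (lithiation–borylation–oxidation) should install the single hydroxyl that becomes the C7 oxygen.

Step 2
Reactants: 4 2,3,5,6-tetramethoxyphenol
Product: 8 1-(2,4-dihydroxy-3,5,6-trimethoxyphenyl)ethan-1-one, via O-acetate 5 (not isolated), via keto acetate 6 (not isolated), via hydroxy keto acetate 7 (not isolated)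
Conditions: AcCl (3 equiv), AlCl3 (4 equiv), CH2Cl2, 0 °C→rt; aq. HCl work-up; then HCl (cat.), MeOH, 40 °C
Reagents that add atoms: acetyl chloride, CC(Cl)=O
Why: Friedel–Crafts acylation with AlCl3 should O-acetylate the phenol, C-acylate the only remaining ring C–H (para to the acetoxy group, between two methoxy groups) and, through chelation of aluminium to the new ketone, cleave one of the two symmetry-equivalent ortho methyl ethers and stop there, as in the acylation of polymethoxybenzenes; acid-catalysed methanolysis then removes the aryl acetate.

Step 3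
Reactants: 8 1-(2,4-dihydroxy-3,5,6-trimethoxyphenyl)ethan-1-one
Product: 9 1-[4-(benzyloxy)-2-hydroxy-3,5,6-trimethoxyphenyl]ethan-1-one
Conditions: BnBr (1.05 equiv), K2CO3 (1.5 equiv), acetone, reflux
Reagents that add atoms: benzyl bromide, BrCc1ccccc1
Why: Williamson etherification should occur at the more acidic 4-OH (para to the acetyl group), because the 2-OH is held in a hydrogen bond to the ketone and is far less nucleophilic under carbonate conditions.

Step 4
Reactants: 9 1-[4-(benzyloxy)-2-hydroxy-3,5,6-trimethoxyphenyl]ethan-1-one
Product: 11 7-(benzyloxy)-5,6,8-trimethoxy-4H-chromen-4-one, via enaminone 10 (not isolated)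
Conditions: Me2NCH(OMe)2 (2 equiv), toluene, 100 °C; concentrate; then AcOH, 80 °C
Reagents that add atoms: N,N-dimethylformamide dimethyl acetal, COC(OC)N(C)C
Why: Condensation of the methyl ketone with the amide acetal should give the E-enaminone, which on acid treatment undergoes intramolecular oxa-Michael addition of the phenol and loss of dimethylamine (enaminone–chromone annulation) to close the pyranone ring.

Step 5
Reactants: 11 7-(benzyloxy)-5,6,8-trimethoxy-4H-chromen-4-one; 12 1,2-dimethoxybenzene (veratrole)
Product: 13 7-(benzyloxy)-2-(3,4-dimethoxyphenyl)-5,6,8-trimethoxy-4H-chromen-4-one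
Conditions: Pd(TFA)2 (15 mol %), AgOAc (3 equiv), CsOPiv (1 equiv), PivOH, veratrole (ca. 30 equiv, cosolvent), 100 °C
Reagents that add atoms: none
Why: Pivalate-assisted palladation (concerted metalation–deprotonation) of veratrole at C4–H should give a (3,4-dimethoxyphenyl)palladium(II) species, which adds across the polarized C2=C3 bond of the vinylogous ester O1–C2=C3–C4=O with the aryl group on the electrophilic β-carbon C2 and palladium on C3 (a palladium enolate); β-hydride elimination then restores C2=C3, so the flavone oxidation level is reached without a separate dehydrogenation, and Ag(I) reoxidizes Pd(0). The closest known reaction type is the Pd(II)/Ag(I)-mediated oxidative C–H/C–H cross-coupling (Fujiwara–Moritani-type arylation) of chromones with simple arenes at C2. No ring is closed and no stereocentre is formed. The step needs C2 over C3 selectivity on the chromone, which the enone polarization secures because aryl transfer is a conjugate carbopalladation; it needs chemoselectivity among ring C–H bonds, which is secured because the benzo ring is oxygenated at C5, C6, C7 and C8 and has none; and it needs C4 over C3 selectivity on veratrole, which is secured sterically (C3–H is flanked by a methoxy group) while C4 and C5 are equivalent by symmetry. Homocoupling of veratrole is tolerable because veratrole is the cheap partner used in excess and chromone 11 is limiting.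

Step 6
Reactants: 13 7-(benzyloxy)-2-(3,4-dimethoxyphenyl)-5,6,8-trimethoxy-4H-chromen-4-one
Product: 14 2-(3,4-dimethoxyphenyl)-7-hydroxy-5,6,8-trimethoxy-4H-chromen-4-one
Conditions: H2 (1 atm), 10% Pd/C, EtOAc–MeOH, rt
Reagents that add atoms: none
Why: Heterogeneous hydrogenolysis of the benzyl aryl ether should be much faster than reduction of the conjugated trisubstituted C2=C3 bond or cleavage of aryl methyl ethers under 1 atm H2 at rt, and frees the C7 phenol.

**Compound list**

1 | 1,2,4,5-tetramethoxybenzene | COc1cc(OC)c(OC)cc1OC | starting material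
2 | (2,3,5,6-tetramethoxyphenyl)lithium | [Li]c1c(OC)c(OC)cc(OC)c1OC | intermediate
3 | dimethyl (2,3,5,6-tetramethoxyphenyl)boronate | COB(OC)c1c(OC)c(OC)cc(OC)c1OC | intermediate
4 | 2,3,5,6-tetramethoxyphenol | Oc1c(OC)c(OC)cc(OC)c1OC | intermediate
5 | 2,3,5,6-tetramethoxyphenyl acetate | CC(=O)Oc1c(OC)c(OC)cc(OC)c1OC | intermediate
6 | 4-acetyl-2,3,5,6-tetramethoxyphenyl acetate | CC(=O)Oc1c(OC)c(OC)c(C(C)=O)c(OC)c1OC | intermediate
7 | 4-acetyl-3-hydroxy-2,5,6-trimethoxyphenyl acetate | CC(=O)Oc1c(OC)c(OC)c(C(C)=O)c(O)c1OC | intermediate
8 | 1-(2,4-dihydroxy-3,5,6-trimethoxyphenyl)ethan-1-one | CC(=O)c1c(O)c(OC)c(O)c(OC)c1OC | intermediate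
9 | 1-[4-(benzyloxy)-2-hydroxy-3,5,6-trimethoxyphenyl]ethan-1-one | CC(=O)c1c(O)c(OC)c(OCc2ccccc2)c(OC)c1OC | intermediate
10 | (E)-1-[4-(benzyloxy)-2-hydroxy-3,5,6-trimethoxyphenyl]-3-(dimethylamino)prop-2-en-1-one | CN(C)/C=C/C(=O)c1c(O)c(OC)c(OCc2ccccc2)c(OC)c1OC | intermediate
11 | 7-(benzyloxy)-5,6,8-trimethoxy-4H-chromen-4-one | O=c1ccoc2c(OC)c(OCc3ccccc3)c(OC)c(OC)c12 | intermediate
12 | 1,2-dimethoxybenzene (veratrole) | COc1ccccc1OC | starting material
13 | 7-(benzyloxy)-2-(3,4-dimethoxyphenyl)-5,6,8-trimethoxy-4H-chromen-4-one | COc1ccc(-c2cc(=O)c3c(OC)c(OC)c(OCc4ccccc4)c(OC)c3o2)cc1OC | intermediate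
14 | 2-(3,4-dimethoxyphenyl)-7-hydroxy-5,6,8-trimethoxy-4H-chromen-4-one | COc1ccc(-c2cc(=O)c3c(OC)c(OC)c(O)c(OC)c3o2)cc1OC | target

**Step count and risks**

Total step count: 6. Longest linear sequence: 6 steps (1 → 14); veratrole 12 enters directly in step 5.

Steps most likely to fail:

Step 5 (key step). Palladation of veratrole at the hindered C3–H instead of C4–H, or slow carbopalladation of the electron-rich, peri-substituted chromone so that veratrole homocoupling and catalyst decomposition dominate, would erode the coupling. The fallback fixes the aryl position through a carbon–boron bond and separates addition from oxidation. It sets out from 11: Pd(II)-catalysed conjugate addition of (3,4-dimethoxyphenyl)boronic acid (Pd(TFA)2, 2,2′-bipyridine, AcOH–H2O, 60–80 °C) should give the racemic flavanone 7-(benzyloxy)-2-(3,4-dimethoxyphenyl)-5,6,8-trimethoxychroman-4-one F1. Dehydrogenation of F1 with catalytic I2 in DMSO at 120 °C should then give 13, where the route is rejoined; the transient C2 stereocentre of F1 is destroyed again, so its configuration is irrelevant.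

Step 2. After O-acetylation the ring is less nucleophilic and its only open position lies between two methoxy groups, so C-acylation may stall; alternatively the Lewis acid may cleave the second ortho ether or other methyl ethers. The fallback reverses the polarity of the acylation. It sets out from 4: O-alkylation with 2-bromopropane (K2CO3, DMF, 60 °C) should give 3-isopropoxy-1,2,4,5-tetramethoxybenzene F2. Lithiation of F2 at its single ring C–H (n-BuLi, TMEDA, THF, 0 °C) and acylation with N-methoxy-N-methylacetamide (−78 °C→rt) should give 1-(4-isopropoxy-2,3,5,6-tetramethoxyphenyl)ethan-1-one F3. BCl3 (CH2Cl2, −78→0 °C) should then cleave the isopropyl ether and, by chelation to the ketone, one of the two equivalent ortho methyl ethers, which returns the route to 8.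

Step 1. Incomplete or twofold lithiation, and over-oxidation of the very electron-rich phenol during the peroxide stage, would lower the throughput of the whole sequence. The fallback avoids both the organolithium and the peroxide. It sets out from 1: monobromination (NBS, MeCN, 0 °C→rt) should give 3-bromo-1,2,4,5-tetramethoxybenzene F4, and Pd-catalysed hydroxylation of F4 (Pd2(dba)3, t-BuXPhos, KOH, dioxane–H2O, 100 °C, then acidification) should give 4, where the route is rejoined.

**Further compounds**

F1 | step 5 | rac-7-(benzyloxy)-2-(3,4-dimethoxyphenyl)-5,6,8-trimethoxychroman-4-one | COc1ccc(C2CC(=O)c3c(OC)c(OC)c(OCc4ccccc4)c(OC)c3O2)cc1OC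
F2 | step 2 | 3-isopropoxy-1,2,4,5-tetramethoxybenzene | CC(C)Oc1c(OC)c(OC)cc(OC)c1OC
F3 | step 2 | 1-(4-isopropoxy-2,3,5,6-tetramethoxyphenyl)ethan-1-one | CC(=O)c1c(OC)c(OC)c(OC(C)C)c(OC)c1OC
F4 | step 1 | 3-bromo-1,2,4,5-tetramethoxybenzene | COc1cc(OC)c(OC)c(Br)c1OC
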